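The acyl chain C1–C6 is cut from its two neighbours (ester C–O bond to the diketo alcohol, C5–C6 bond to the pyranone), and C1–C5 is folded into a δ-lactone whose ring holds O, C1, C2, C3, C4 and C5. The anti,anti stereotriad C2-Me/C3-OH/C4-Me is all-cis in this ring, with both methyls equatorial. The key step closes the ring by a samarium Reformatsky reaction that forms the C3–C4 bond and both new stereocentres at once, guided by C2. Its precursor is an open-chain (S)-aldehyde (C3) whose C1 oxygen carries a racemic 2-bromopropanoate, made from methyl (R)-3-hydroxy-2-methylpropanoate.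

Key step: step 6

Locants C1–C6 below are those of the acyl chain of the target: C1 ester carbon, C3 carbinol, C5 ketone, C6 the carbon bound to the pyranone.

Remark: C6 lies between the C5 ketone and the pyranone ring and epimerises through its enol, so it is carried as a mixture of epimers from step 9 and fixed only in step 19, by separation of the (6S) epimer and re-equilibration of the (6R) epimer.

Step 1
Reactants: 1 methyl (R)-3-hydroxy-2-methylpropanoate
Product: 2 methyl (R)-3-[(tert-butyldimethylsilyl)oxy]-2-methylpropanoate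
Conditions: TBSCl, imidazole, CH2Cl2, 0 °C → rt
Reagents that add atoms: tert-butyldimethylsilyl chloride, CC(C)(C)[Si](C)(C)Cl
Why: Silyl ether formation at a primary alcohol under imidazole buffering, which does not touch the α-stereocentre of the ester.

Step 2
Reactants: 2 methyl (R)-3-[(tert-butyldimethylsilyl)oxy]-2-methylpropanoate
Product: 3 (S)-3-[(tert-butyldimethylsilyl)oxy]-2-methylpropan-1-ol
Conditions: iBu2AlH, CH2Cl2, −78 → −20 °C; aq. KNaC4H4O6 (tartrate)
Reagents that add atoms: none
Why: Low-temperature hydride reduction of the ester to the primary alcohol, kept cold because silyl migration in this mono-protected prochiral diol would racemise it.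

Step 3
Reactants: 3 (S)-3-[(tert-butyldimethylsilyl)oxy]-2-methylpropan-1-ol; 4 2-bromopropanoyl bromide (racemic)
Product: 5 (S)-3-[(tert-butyldimethylsilyl)oxy]-2-methylpropyl 2-bromopropanoate (both configurations at the C–Br carbon)
Conditions: pyridine, CH2Cl2, 0 °C
Reagents that add atoms: none
Why: O-Acylation of a primary alcohol by an acyl bromide with pyridine as acid scavenger; the bromide centre is left racemic on purpose because it becomes planar in the enolate of step 6.

Step 4
Reactants: 5 (S)-3-[(tert-butyldimethylsilyl)oxy]-2-methylpropyl 2-bromopropanoate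
Product: 6 (R)-3-hydroxy-2-methylpropyl 2-bromopropanoate
Conditions: HF·pyridine, pyridine, THF, 0 °C
Reagents that add atoms: none
Why: Buffered, non-basic desilylation of a primary silyl ether, chosen because base would displace the bromide and trigger 1,3-acyl migration, which turns 6 into its enantiomer; 6 is not stored.

Step 5
Reactants: 6 (R)-3-hydroxy-2-methylpropyl 2-bromopropanoate
Product: 7 (S)-2-methyl-3-oxopropyl 2-bromopropanoate
Conditions: Dess–Martin periodinane, CH2Cl2, 0 °C → rt
Reagents that add atoms: none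
Why: Dess–Martin oxidation of a primary alcohol under near-neutral conditions, which should neither enolise the α-centre nor eliminate the β-acyloxy group; 7 is used at once.

Step 6
Reactants: 7 (S)-2-methyl-3-oxopropyl 2-bromopropanoate
Product: 9 (3S,4S,5S)-4-hydroxy-3,5-dimethyltetrahydro-2H-pyran-2-one, via samarium ester enolate 8 (not isolated)
Conditions: SmI2 (2.2 equiv), THF, −78 °C, slow addition of 7; 0.1 M HCl
Reagents that add atoms: none
Why: Divalent samarium gives up two electrons in turn, bromide leaves, and the ester enolate 8 of trivalent samarium adds through carbon to the aldehyde held on the same ester oxygen; this is the samarium Reformatsky lactonisation known for β-(α-bromoacyloxy) aldehydes and ketones. The lactone closes in a 6-(enolendo)-exo-trig mode, since the enolate C=C lies inside the forming ring and the aldehyde C=O outside it. Samarium is bound to the enolate oxygen and to the aldehyde oxygen, so the forming lactone chair is fused to a six-membered chelate, and in this bridged array the new C–O bond at lactone C4 (chain C3) has to be axial. The existing methyl at lactone C5 (chain C2) takes the equatorial place in that chair, which decides the aldehyde face and gives the 4,5-cis relation (1,2-induction). The new methyl at lactone C3 (chain C4) becomes equatorial, cis to both neighbours, when it stands cis to the O–Sm bond of the chelated enolate, and this is also the more stable configuration at this enolisable centre. The step needs 1,2-induction and simple selectivity to agree on the all-cis isomer; the rigid bridged transition state and the non-basic medium, which leaves the aldehyde α-centre intact, should secure this.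

Step 7
Reactants: 9 (3S,4S,5S)-4-hydroxy-3,5-dimethyltetrahydro-2H-pyran-2-one
Product: 10 (3S,4S,5S)-4-[(tert-butyldimethylsilyl)oxy]-3,5-dimethyltetrahydro-2H-pyran-2-one
Conditions: TBSOTf, 2,6-lutidine, CH2Cl2, −78 → 0 °C
Reagents that add atoms: tert-butyldimethylsilyl trifluoromethanesulfonate, CC(C)(C)[Si](C)(C)OS(=O)(=O)C(F)(F)F
Why: Silyl ether formation at the hindered axial alcohol with a silyl triflate and a non-nucleophilic base, needed because free O3 would be oxidised in steps 10 and 18 and would act as a β-hydroxy ketone in step 17.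

Step 8
Reactants: 11 pentan-3-one; 12 propanoic acid (2 equiv)
Product: 13 2,6-diethyl-3,5-dimethyl-4H-pyran-4-one
Conditions: polyphosphoric acid, 150 °C
Reagents that add atoms: none
Why: Acid-mediated C-acylation of the ketone at both α-carbons followed by cyclodehydration of the 1,3,5-triketone (polyphosphoric acid pyranone synthesis).

Step 9
Reactants: 10 (3S,4S,5S)-4-[(tert-butyldimethylsilyl)oxy]-3,5-dimethyltetrahydro-2H-pyran-2-one; 13 2,6-diethyl-3,5-dimethyl-4H-pyran-4-one
Product: 15 (4S,5S,6S)-5-[(tert-butyldimethylsilyl)oxy]-2-(6-ethyl-3,5-dimethyl-4-oxo-4H-pyran-2-yl)-7-hydroxy-4,6-dimethylheptan-3-one (both epimers at heptanone C2 = chain C6), via lateral lithium anion 14 (not isolated)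
Conditions: 13 (2.2 equiv), LiN(iPr)2 (2.1 equiv), THF, −78 °C; 10; AcOH, −78 °C
Reagents that add atoms: none
Why: Lateral (vinylogous) deprotonation of the 2-ethylpyranone gives the extended enolate 14, which attacks the lactone carbonyl through its exocyclic carbon (Claisen-type C-acylation by a lactone), the acidic product being shielded from a second addition as its enolate; C6 forms without control, and 15 may sit partly as its six-membered lactol.

Step 10
Reactants: 15 hydroxy ketone (both C6 epimers)
Product: 16 (2R,3S,4S)-3-[(tert-butyldimethylsilyl)oxy]-6-(6-ethyl-3,5-dimethyl-4-oxo-4H-pyran-2-yl)-2,4-dimethyl-5-oxoheptanal (both C6 epimers)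
Conditions: Dess–Martin periodinane, pyridine, CH2Cl2, 0 °C
Reagents that add atoms: none
Why: Dess–Martin oxidation acts on the open hydroxy ketone and cannot turn the fully substituted lactol carbon into a lactone, so the C1 aldehyde is the only outcome; 16 is used at once because C6 could add to C1 in an intramolecular aldol reaction.

Step 11
Reactants: 17 methyl 4-oxotetrahydro-2H-thiopyran-3-carboxylate
Product: 18 methyl 1,4-dioxa-8-thiaspiro[4.5]decane-6-carboxylate (racemic)
Conditions: HOCH2CH2OH, TsOH (cat.), toluene, reflux, Dean–Stark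
Reagents that add atoms: ethane-1,2-diol, OCCO
Why: Acid-catalysed ketalisation of the ketone of a β-keto ester with azeotropic removal of water (dioxolane formation).

Step 12
Reactants: 18 methyl 1,4-dioxa-8-thiaspiro[4.5]decane-6-carboxylate
Product: 19 (1,4-dioxa-8-thiaspiro[4.5]decan-6-yl)methanol (racemic)
Conditions: LiAlH4, THF, 0 °C
Reagents that add atoms: none
Why: Hydride reduction of the ester to the primary alcohol; ketal and sulfide are inert to LiAlH4.

Step 13
Reactants: 19 (1,4-dioxa-8-thiaspiro[4.5]decan-6-yl)methanol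
Product: 20 1,4-dioxa-8-thiaspiro[4.5]decane-6-carbaldehyde (racemic)
Conditions: Dess–Martin periodinane, pyridine, CH2Cl2, 0 °C
Reagents that add atoms: none
Why: Dess–Martin oxidation of the primary alcohol, which should leave the dialkyl sulfide alone at 0 °C; the α-centre is racemic and is meant to racemise further in step 14.

Step 14
Reactants: 20 1,4-dioxa-8-thiaspiro[4.5]decane-6-carbaldehyde; 21 tetrahydro-4H-thiopyran-4-one
Product: 22 (3R)-3-[(S)-[(6R)-1,4-dioxa-8-thiaspiro[4.5]decan-6-yl](hydroxy)methyl]tetrahydro-4H-thiopyran-4-one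
Conditions: (R)-proline (0.5 equiv), DMSO, H2O (a few equiv), rt, 21 in excess
Reagents that add atoms: none
Why: Proline-catalysed direct aldol reaction through the enamine of 21: the (R)-catalyst sets the ketone α-centre and the carbinol (anti), Felkin addition selects one aldehyde enantiomer, and the other is fed in by racemisation through its enol (dynamic kinetic resolution).

Step 15
Reactants: 22 aldol adduct
Product: 23 (4R,5S,6R)-6-(2-ethyl-1,3-dioxolan-2-yl)-5-hydroxy-4-methylheptan-3-one
Conditions: Raney Ni, EtOH, reflux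
Reagents that add atoms: none
Why: Raney nickel hydrogenolysis of the four C–S bonds (desulfurisation) turns both rings into methyl and ethyl groups and unveils the open dipropionate chain without touching the stereocentres.

Step 16
Reactants: 23 (4R,5S,6R)-6-(2-ethyl-1,3-dioxolan-2-yl)-5-hydroxy-4-methylheptan-3-one
Product: 24 (4R,6R)-5-hydroxy-4,6-dimethylnonane-3,7-dione
Conditions: PPTS, acetone/H2O, 50 °C
Reagents that add atoms: water, O
Why: Mild acid hydrolysis of the dioxolane (ketal cleavage) frees the second ketone; the product is pseudo-C2-symmetric, so its carbinol carbon is no longer a stereocentre.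

Step 17
Reactants: 16 keto aldehyde (both C6 epimers); 24 (4R,6R)-5-hydroxy-4,6-dimethylnonane-3,7-dione
Product: 25 (3R,4S,5S,6R)-3-hydroxy-4,6-dimethyl-7-oxononan-5-yl (2R,3R,4S)-3-[(tert-butyldimethylsilyl)oxy]-6-(6-ethyl-3,5-dimethyl-4-oxo-4H-pyran-2-yl)-2,4-dimethyl-5-oxoheptanoate (both C6 epimers)
Conditions: SmI2 (0.3 equiv), THF, −10 °C, 24 in excess
Reagents that add atoms: none
Why: Evans–Tishchenko reaction: trivalent samarium holds the β-hydroxy ketone and its hemiacetal with 16, and hydride transfer to the ketone gives the ester of the hindered carbinol under neutral conditions with a 1,3-anti alcohol that step 18 removes; the two ketones of 24 are diastereotopic, so 25 is one of two possible 1,3-anti products, both leading to 26.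

Step 18
Reactants: 25 hydroxy ester (both C6 epimers)
Product: 26 (4R,6R)-4,6-dimethyl-3,7-dioxononan-5-yl (2R,3R,4S)-3-[(tert-butyldimethylsilyl)oxy]-6-(6-ethyl-3,5-dimethyl-4-oxo-4H-pyran-2-yl)-2,4-dimethyl-5-oxoheptanoate (both C6 epimers)
Conditions: Dess–Martin periodinane, pyridine, CH2Cl2, 0 °C → rt
Reagents that add atoms: none
Why: Dess–Martin oxidation of the secondary alcohol restores the second ketone without strong base, which would eliminate the β-acyloxy ketone.

Step 19
Reactants: 26 silyl ether (both C6 epimers)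
Product: 27 (4R,6R)-4,6-dimethyl-3,7-dioxononan-5-yl (2R,3R,4S,6S)-6-(6-ethyl-3,5-dimethyl-4-oxo-4H-pyran-2-yl)-3-hydroxy-2,4-dimethyl-5-oxoheptanoate
Conditions: HF·pyridine, pyridine, THF, 0 °C → rt; chromatographic separation of the C6 epimers
Reagents that add atoms: none
Why: Buffered fluoride desilylation of the secondary silyl ether should not eliminate or shift the ester; the (6S) epimer is then separated, and the (6R) epimer is re-equilibrated through its enol with a weak amine base (imidazole, CH2Cl2) and separated again.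

Compound list
1 | methyl (R)-3-hydroxy-2-methylpropanoate | COC(=O)[C@H](C)CO | starting material
2 | methyl (R)-3-[(tert-butyldimethylsilyl)oxy]-2-methylpropanoate | COC(=O)[C@H](C)CO[Si](C)(C)C(C)(C)C | intermediate
3 | (S)-3-[(tert-butyldimethylsilyl)oxy]-2-methylpropan-1-ol | OC[C@H](C)CO[Si](C)(C)C(C)(C)C | intermediate
4 | 2-bromopropanoyl bromide (racemic) | CC(Br)C(Br)=O | starting material
5 | (S)-3-[(tert-butyldimethylsilyl)oxy]-2-methylpropyl 2-bromopropanoate | CC(Br)C(=O)OC[C@H](C)CO[Si](C)(C)C(C)(C)C | intermediate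
6 | (R)-3-hydroxy-2-methylpropyl 2-bromopropanoate | CC(Br)C(=O)OC[C@H](C)CO | intermediate
7 | (S)-2-methyl-3-oxopropyl 2-bromopropanoate | CC(Br)C(=O)OC[C@H](C)C=O | intermediate
8 | samarium ester enolate of 7 (diiodosamarium on the enolate oxygen, methyl cis to O–Sm) | C/C=C(\O[Sm](I)I)OC[C@H](C)C=O | intermediate
9 | (3S,4S,5S)-4-hydroxy-3,5-dimethyltetrahydro-2H-pyran-2-one | O=C1OC[C@H](C)[C@H](O)[C@@H]1C | intermediate
10 | (3S,4S,5S)-4-[(tert-butyldimethylsilyl)oxy]-3,5-dimethyltetrahydro-2H-pyran-2-one | O=C1OC[C@H](C)[C@H](O[Si](C)(C)C(C)(C)C)[C@@H]1C | intermediate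
11 | pentan-3-one | CCC(=O)CC | starting material
12 | propanoic acid | CCC(=O)O | starting material
13 | 2,6-diethyl-3,5-dimethyl-4H-pyran-4-one | CCc1oc(CC)c(C)c(=O)c1C | intermediate
14 | lithium 6-ethyl-2-ethylidene-3,5-dimethyl-2H-pyran-4-olate (lateral anion of 13) | [Li+].CC=C1OC(CC)=C(C)C([O-])=C1C | intermediate
15 | (4S,5S,6S)-5-[(tert-butyldimethylsilyl)oxy]-2-(6-ethyl-3,5-dimethyl-4-oxo-4H-pyran-2-yl)-7-hydroxy-4,6-dimethylheptan-3-one, both C2 epimers (chain C6) | OC[C@H](C)[C@H](O[Si](C)(C)C(C)(C)C)[C@H](C)C(=O)C(C)c1oc(CC)c(C)c(=O)c1C | intermediate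
16 | (2R,3S,4S)-3-[(tert-butyldimethylsilyl)oxy]-6-(6-ethyl-3,5-dimethyl-4-oxo-4H-pyran-2-yl)-2,4-dimethyl-5-oxoheptanal, both C6 epimers | O=C[C@H](C)[C@H](O[Si](C)(C)C(C)(C)C)[C@H](C)C(=O)C(C)c1oc(CC)c(C)c(=O)c1C | intermediate
17 | methyl 4-oxotetrahydro-2H-thiopyran-3-carboxylate | COC(=O)C1CSCCC1=O | starting material
18 | methyl 1,4-dioxa-8-thiaspiro[4.5]decane-6-carboxylate (racemic) | COC(=O)C1CSCCC12OCCO2 | intermediate
19 | (1,4-dioxa-8-thiaspiro[4.5]decan-6-yl)methanol (racemic) | OCC1CSCCC12OCCO2 | intermediate
20 | 1,4-dioxa-8-thiaspiro[4.5]decane-6-carbaldehyde (racemic) | O=CC1CSCCC12OCCO2 | intermediate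
21 | tetrahydro-4H-thiopyran-4-one | O=C1CCSCC1 | starting material
22 | (3R)-3-[(S)-[(6R)-1,4-dioxa-8-thiaspiro[4.5]decan-6-yl](hydroxy)methyl]tetrahydro-4H-thiopyran-4-one | O=C1CCSC[C@@H]1[C@H](O)[C@H]1CSCCC12OCCO2 | intermediate
23 | (4R,5S,6R)-6-(2-ethyl-1,3-dioxolan-2-yl)-5-hydroxy-4-methylheptan-3-one | CCC(=O)[C@H](C)[C@H](O)[C@@H](C)C1(CC)OCCO1 | intermediate
24 | (4R,6R)-5-hydroxy-4,6-dimethylnonane-3,7-dione | CCC(=O)[C@H](C)C(O)[C@@H](C)C(=O)CC | intermediate
25 | (3R,4S,5S,6R)-3-hydroxy-4,6-dimethyl-7-oxononan-5-yl (2R,3R,4S)-3-[(tert-butyldimethylsilyl)oxy]-6-(6-ethyl-3,5-dimethyl-4-oxo-4H-pyran-2-yl)-2,4-dimethyl-5-oxoheptanoate, both C6 epimers | CC[C@@H](O)[C@H](C)[C@H](OC(=O)[C@H](C)[C@H](O[Si](C)(C)C(C)(C)C)[C@H](C)C(=O)C(C)c1oc(CC)c(C)c(=O)c1C)[C@@H](C)C(=O)CC | intermediate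
26 | (4R,6R)-4,6-dimethyl-3,7-dioxononan-5-yl (2R,3R,4S)-3-[(tert-butyldimethylsilyl)oxy]-6-(6-ethyl-3,5-dimethyl-4-oxo-4H-pyran-2-yl)-2,4-dimethyl-5-oxoheptanoate, both C6 epimers | CCC(=O)[C@H](C)C(OC(=O)[C@H](C)[C@H](O[Si](C)(C)C(C)(C)C)[C@H](C)C(=O)C(C)c1oc(CC)c(C)c(=O)c1C)[C@@H](C)C(=O)CC | intermediate
27 | (4R,6R)-4,6-dimethyl-3,7-dioxononan-5-yl (2R,3R,4S,6S)-6-(6-ethyl-3,5-dimethyl-4-oxo-4H-pyran-2-yl)-3-hydroxy-2,4-dimethyl-5-oxoheptanoate | CCC(=O)[C@H](C)C(OC(=O)[C@H](C)[C@H](O)[C@H](C)C(=O)[C@@H](C)c1oc(CC)c(C)c(=O)c1C)[C@@H](C)C(=O)CC | target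

Total step count: 19.
Longest linear sequence: 12 steps (1–7, 9, 10, 17, 18, 19) from 1; side branches are step 8 (pyranone) and steps 11–16 (diketo alcohol).

Steps most likely to fail

1. Step 6. The enolate may close through more than one transition state, so that facial selection at the aldehyde or the simple selectivity is poor and a mixture of lactone diastereomers results. The fallback sets out from 9 (taken as the diastereomer mixture, in which the C5 centre from 1 is intact) and comes back at 9. The mixture is oxidised with Dess–Martin periodinane to the β-keto lactone, which exists as the enol (S)-4-hydroxy-3,5-dimethyl-5,6-dihydro-2H-pyran-2-one F1. Hydrogenation of F1 over Raney Ni (H2, 50 bar, EtOAc) should add both hydrogens cis, from the face opposite the C5 methyl, and return all-cis 9. The C3 and C4 centres are then set by heterogeneous hydrogenation and not by the aldol closure.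

2. Step 9. Proton transfer from the lactone α-position to the basic anion may compete with addition and be followed by loss of the β-silyloxy group; the freed C1 alkoxide may also take over the silyl group or hold the product as a lactol that resists step 10. The fallback sets out from 10 and comes back at 15. Lactone 10 is opened with MeNHOMe·HCl and Me3Al (CH2Cl2, 0 °C) to (2S,3S,4S)-3-[(tert-butyldimethylsilyl)oxy]-5-hydroxy-N-methoxy-N,2,4-trimethylpentanamide F2. This is silylated at once (Et3SiCl, imidazole) to (2S,3S,4S)-3-[(tert-butyldimethylsilyl)oxy]-N-methoxy-N,2,4-trimethyl-5-[(triethylsilyl)oxy]pentanamide F3. Anion 14 is then acylated by F3, whose chelated adduct cannot over-react and carries no alkoxide, to give (4S,5S,6S)-5-[(tert-butyldimethylsilyl)oxy]-2-(6-ethyl-3,5-dimethyl-4-oxo-4H-pyran-2-yl)-4,6-dimethyl-7-[(triethylsilyl)oxy]heptan-3-one F4 (both C2 epimers). The primary triethylsilyl ether is removed with PPTS in MeOH at 0 °C, which leaves the secondary silyl ether, to give 15.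

3. Step 17. The keto aldehyde 16 may be consumed by intramolecular aldol addition of C6 to C1, or by pinacol coupling, before the hindered hemiacetal transfers hydride. The fallback sets out from 16 and comes back at 26, so that steps 17 and 18 are not needed. Aldehyde 16 is oxidised (NaClO2, NaH2PO4, 2-methylbut-2-ene, tBuOH/H2O) to (2R,3R,4S)-3-[(tert-butyldimethylsilyl)oxy]-6-(6-ethyl-3,5-dimethyl-4-oxo-4H-pyran-2-yl)-2,4-dimethyl-5-oxoheptanoic acid F5 (both C6 epimers). F5 is esterified with 24 under Yamaguchi conditions (2,4,6-trichlorobenzoyl chloride, Et3N, toluene; then 24, DMAP) to give 26 directly.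

Further compounds
F1 | step 6 | (S)-4-hydroxy-3,5-dimethyl-5,6-dihydro-2H-pyran-2-one | O=C1OC[C@H](C)C(O)=C1C
F2 | step 9 | (2S,3S,4S)-3-[(tert-butyldimethylsilyl)oxy]-5-hydroxy-N-methoxy-N,2,4-trimethylpentanamide | OC[C@H](C)[C@H](O[Si](C)(C)C(C)(C)C)[C@H](C)C(=O)N(C)OC
F3 | step 9 | (2S,3S,4S)-3-[(tert-butyldimethylsilyl)oxy]-N-methoxy-N,2,4-trimethyl-5-[(triethylsilyl)oxy]pentanamide | CC[Si](CC)(CC)OC[C@H](C)[C@H](O[Si](C)(C)C(C)(C)C)[C@H](C)C(=O)N(C)OC
F4 | step 9 | (4S,5S,6S)-5-[(tert-butyldimethylsilyl)oxy]-2-(6-ethyl-3,5-dimethyl-4-oxo-4H-pyran-2-yl)-4,6-dimethyl-7-[(triethylsilyl)oxy]heptan-3-one, both C2 epimers | CC[Si](CC)(CC)OC[C@H](C)[C@H](O[Si](C)(C)C(C)(C)C)[C@H](C)C(=O)C(C)c1oc(CC)c(C)c(=O)c1C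
F5 | step 17 | (2R,3R,4S)-3-[(tert-butyldimethylsilyl)oxy]-6-(6-ethyl-3,5-dimethyl-4-oxo-4H-pyran-2-yl)-2,4-dimethyl-5-oxoheptanoic acid, both C6 epimers | OC(=O)[C@H](C)[C@H](O[Si](C)(C)C(C)(C)C)[C@H](C)C(=O)C(C)c1oc(CC)c(C)c(=O)c1C
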